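The route rests on cutting the diarylmethane bond between C6 of the methyl-bearing catechol ring A and the benzylic carbon on C5′ of ring B (each ring numbered as in herbertenediol: 1,2-diol, 3-cyclopentyl, 5-methyl). Because that carbon is para to the C2′ hydroxyl, ring B is unmasked as a p-quinone methide: a herbertenediol unit silylated at its unhindered O1′ is oxidised at its p-cresol motif, and C6 of a second, free herbertenediol, the only open site ortho to a hydroxyl, adds to the exocyclic methylene. One operation forges the bond and rearomatises ring B. Both partners come from (S)-herbertenediol, made by asymmetric conjugate arylation of 3-methylcyclopentenone.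

Key step: step 9

Remark (assumption): the facial sense of the Pd/pyridine-oxazoline arylation with this ortho-methoxy boronic acid is taken to follow that of simple arylboronic acids; should the opposite sense be found, the antipodal ligand is used.

Remark: the quaternary stereocenter is set once (step 2) and never touched again; the changes of its descriptor (S → R → S) along the route come only from changed CIP priorities.

**Step 1**
Reactants: 1 3,4-dimethoxytoluene
Product: 3 (2,3-dimethoxy-5-methylphenyl)boronic acid, via aryllithium 2 (not isolated)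
Conditions: n-BuLi, TMEDA, THF, 0 °C → rt; B(OMe)3, −78 °C → rt; 1 M HCl
Reagents that add atoms: trimethyl borate COB(OC)OC; water O
Why: Directed ortho-metalation, in which the C1 methoxy group steers lithiation to C6, the ortho position not flanked by the methyl group, followed by borylation and hydrolysis.

**Step 2**
Reactants: 3 (2,3-dimethoxy-5-methylphenyl)boronic acid; 4 3-methylcyclopent-2-en-1-one
Product: 5 (S)-3-(2,3-dimethoxy-5-methylphenyl)-3-methylcyclopentan-1-one
Conditions: Pd(OCOCF3)2 (10 mol %), (R)-t-BuPyOx [(R)-4-tert-butyl-2-(pyridin-2-yl)-4,5-dihydrooxazole] (12 mol %), NH4PF6, H2O, ClCH2CH2Cl, 50 °C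
Reagents that add atoms: none
Why: Pd(II)/pyridine-oxazoline-catalysed asymmetric conjugate addition of an arylboronic acid to a β-substituted cyclic enone (transmetalation, enantio-determining carbopalladation, protonolysis of the Pd enolate) should set the quaternary stereocenter, the (R)-ligand being chosen because the (S)-ligand delivers (R)-3-aryl-3-methylcycloalkanones and the CIP ordering is the same here.

**Step 3**
Reactants: 5 (S)-3-(2,3-dimethoxy-5-methylphenyl)-3-methylcyclopentan-1-one
Product: 7 (R)-4-(2,3-dimethoxy-5-methylphenyl)-4-methylcyclopent-2-en-1-one, via trimethylsilyl enol ether 6 (not isolated)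
Conditions: LDA, TMSCl, THF, −78 °C; then Pd(OAc)2 (1.1 equiv), MeCN, rt
Reagents that add atoms: none
Why: Saegusa–Ito dehydrogenation, in which kinetic deprotonation occurs at C5 away from the quaternary carbon and β-hydride elimination can only involve C4 because C3 bears no hydrogen, so the 4,4-disubstituted enone is the only possible enone.

**Step 4**
Reactants: 7 (R)-4-(2,3-dimethoxy-5-methylphenyl)-4-methylcyclopent-2-en-1-one
Product: 9 (R)-4-(2,3-dimethoxy-5-methylphenyl)-4,5,5-trimethylcyclopent-2-en-1-one, via monomethylated enone 8 (not isolated)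
Conditions: LDA, THF, −78 °C; MeI; then LDA, −78 °C; MeI, DMPU, −78 °C → rt
Reagents that add atoms: iodomethane CI
Why: α′-Alkylation of a 4,4-disubstituted cyclopentenone, whose C5 is the only enolisable position (no γ-hydrogen), so two successive enolate methylations can only build the gem-dimethyl group next to the quaternary carbon.

**Step 5**
Reactants: 9 (R)-4-(2,3-dimethoxy-5-methylphenyl)-4,5,5-trimethylcyclopent-2-en-1-one
Product: 10 (R)-3-(2,3-dimethoxy-5-methylphenyl)-2,2,3-trimethylcyclopentan-1-one
Conditions: H2 (1 atm), 10 % Pd/C, EtOAc, rt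
Reagents that add atoms: none
Why: Heterogeneous catalytic hydrogenation of the disubstituted enone C=C bond, under which the ketone and the aryl ethers are inert.

**Step 6**
Reactants: 10 (R)-3-(2,3-dimethoxy-5-methylphenyl)-2,2,3-trimethylcyclopentan-1-one
Product: 12 (S)-1,2-dimethoxy-5-methyl-3-(1,2,2-trimethylcyclopentyl)benzene, via hydrazone 11 (not isolated)
Conditions: N2H4·H2O, KOH, diethylene glycol, 130 °C, then 200 °C
Reagents that add atoms: none
Why: Wolff–Kishner reduction (Huang–Minlon procedure) of a non-enolisable cyclopentanone, the standard deoxygenation of 2,2,3-trimethyl-3-arylcyclopentanones, which cannot disturb the quaternary stereocenter.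

**Step 7**
Reactants: 12 (S)-1,2-dimethoxy-5-methyl-3-(1,2,2-trimethylcyclopentyl)benzene
Product: 13 (S)-5-methyl-3-(1,2,2-trimethylcyclopentyl)benzene-1,2-diol [(S)-herbertenediol]
Conditions: BBr3, CH2Cl2, −78 °C → rt; H2O
Reagents that add atoms: none
Why: Lewis acid cleavage of both aryl methyl ethers by BBr3 through aryloxyboron bromides and hydrolysis.

**Step 8**
Reactants: 13 (S)-herbertenediol
Product: 14 (S)-2-[(tert-butyldimethylsilyl)oxy]-4-methyl-6-(1,2,2-trimethylcyclopentyl)phenol
Conditions: TBSCl (1.05 equiv), imidazole, CH2Cl2, 0 °C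
Reagents that add atoms: tert-butyldimethylsilyl chloride CC(C)(C)[Si](C)(C)Cl
Why: Sterically controlled mono-silylation, since O1–H is flanked only by a ring C–H whereas O2–H is buttressed by the quaternary cyclopentyl group, and any O2 silyl ether can migrate to the less hindered O1 under the basic conditions.

**Step 9**
Reactants: 14 (S)-2-[(tert-butyldimethylsilyl)oxy]-4-methyl-6-(1,2,2-trimethylcyclopentyl)phenol; 13 (S)-herbertenediol (2 equiv)
Product: 16 3-({3-[(tert-butyldimethylsilyl)oxy]-4-hydroxy-5-[(1S)-1,2,2-trimethylcyclopentyl]phenyl}methyl)-4-methyl-6-[(1S)-1,2,2-trimethylcyclopentyl]benzene-1,2-diol, via p-quinone methide 15 (not isolated)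
Conditions: Ag2O (5 equiv), 4 Å MS, CH2Cl2 (0.02 M), rt, dark; filtered (Celite, Ar) onto 13 in CH2Cl2, −40 °C; CF3CO2H (10 mol %), −40 → 0 °C
Reagents that add atoms: none
Why: Ag2O should oxidise the p-cresol 14 through its phenoxyl radical (disproportionation) to the p-quinone methide 15, which is possible only because O1′ is silylated and o-quinone formation is thereby excluded; after removal of the silver salts, acid activates 15 as a p-hydroxybenzyl cation equivalent and C6 of catechol 13 adds to the exocyclic methylene in a 1,6-conjugate (vinylogous Friedel–Crafts) addition that rearomatises ring B. The closest known reaction types are the acid-catalysed 1,6-addition of phenols and other electron-rich arenes to p-quinone methides and the Ag2O generation of quinone methides from 2,6-disubstituted 4-methylphenols. No ring is closed and no stereocenter is formed, the two quaternary centres being remote from the reacting atoms and carried through unchanged. Site selectivity on 13 is secured by the substrate, because C6 is ortho to the free O1–H and para to the cyclopentyl-bearing carbon, whereas the only other ring C–H (C4) is wedged between the quaternary cyclopentyl group and the methyl group. O-Alkylation of 13 is reversible under acid and should funnel to the C-alkylated product. Cross-coupling over self-coupling is secured by oxidising 14 completely before 13 is added, since 15 has no nucleophilic carbon, and by the excess of 13.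

**Step 10**
Reactants: 16 mono-TBS ether of the target
Product: 17 3-({3,4-dihydroxy-5-[(1S)-1,2,2-trimethylcyclopentyl]phenyl}methyl)-4-methyl-6-[(1S)-1,2,2-trimethylcyclopentyl]benzene-1,2-diol (target)
Conditions: KHF2, MeOH (degassed), rt
Reagents that add atoms: none
Why: Fluoride-mediated cleavage of an aryl silyl ether with mildly acidic KHF2, under which the oxidation-prone catechols are not deprotonated.

**Compound list**
1 | 3,4-dimethoxytoluene (1,2-dimethoxy-4-methylbenzene) | COc1ccc(C)cc1OC | starting material
2 | (2,3-dimethoxy-5-methylphenyl)lithium | [Li]c1cc(C)cc(OC)c1OC | intermediate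
3 | (2,3-dimethoxy-5-methylphenyl)boronic acid | COc1cc(C)cc(B(O)O)c1OC | intermediate
4 | 3-methylcyclopent-2-en-1-one | CC1=CC(=O)CC1 | starting material
5 | (S)-3-(2,3-dimethoxy-5-methylphenyl)-3-methylcyclopentan-1-one | COc1cc(C)cc([C@@]2(C)CCC(=O)C2)c1OC | intermediate
6 | (S)-{[4-(2,3-dimethoxy-5-methylphenyl)-4-methylcyclopent-1-en-1-yl]oxy}trimethylsilane | COc1cc(C)cc([C@@]2(C)CC=C(O[Si](C)(C)C)C2)c1OC | intermediate
7 | (R)-4-(2,3-dimethoxy-5-methylphenyl)-4-methylcyclopent-2-en-1-one | COc1cc(C)cc([C@@]2(C)C=CC(=O)C2)c1OC | intermediate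
8 | (4S)-4-(2,3-dimethoxy-5-methylphenyl)-4,5-dimethylcyclopent-2-en-1-one (C5 epimers) | COc1cc(C)cc([C@@]2(C)C=CC(=O)C2C)c1OC | intermediate
9 | (R)-4-(2,3-dimethoxy-5-methylphenyl)-4,5,5-trimethylcyclopent-2-en-1-one | COc1cc(C)cc([C@@]2(C)C=CC(=O)C2(C)C)c1OC | intermediate
10 | (R)-3-(2,3-dimethoxy-5-methylphenyl)-2,2,3-trimethylcyclopentan-1-one | COc1cc(C)cc([C@@]2(C)CCC(=O)C2(C)C)c1OC | intermediate
11 | (S)-[3-(2,3-dimethoxy-5-methylphenyl)-2,2,3-trimethylcyclopentylidene]hydrazine | COc1cc(C)cc([C@@]2(C)CCC(=NN)C2(C)C)c1OC | intermediate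
12 | (S)-1,2-dimethoxy-5-methyl-3-(1,2,2-trimethylcyclopentyl)benzene | COc1cc(C)cc([C@@]2(C)CCCC2(C)C)c1OC | intermediate
13 | (S)-5-methyl-3-(1,2,2-trimethylcyclopentyl)benzene-1,2-diol [(S)-herbertenediol] | Cc1cc(O)c(O)c([C@@]2(C)CCCC2(C)C)c1 | intermediate
14 | (S)-2-[(tert-butyldimethylsilyl)oxy]-4-methyl-6-(1,2,2-trimethylcyclopentyl)phenol | Cc1cc(O[Si](C)(C)C(C)(C)C)c(O)c([C@@]2(C)CCCC2(C)C)c1 | intermediate
15 | (S)-2-[(tert-butyldimethylsilyl)oxy]-4-methylidene-6-(1,2,2-trimethylcyclopentyl)cyclohexa-2,5-dien-1-one | C=C1C=C(O[Si](C)(C)C(C)(C)C)C(=O)C([C@@]2(C)CCCC2(C)C)=C1 | intermediate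
16 | 3-({3-[(tert-butyldimethylsilyl)oxy]-4-hydroxy-5-[(1S)-1,2,2-trimethylcyclopentyl]phenyl}methyl)-4-methyl-6-[(1S)-1,2,2-trimethylcyclopentyl]benzene-1,2-diol | Cc1cc([C@@]2(C)CCCC2(C)C)c(O)c(O)c1Cc1cc(O[Si](C)(C)C(C)(C)C)c(O)c([C@@]2(C)CCCC2(C)C)c1 | intermediate
17 | 3-({3,4-dihydroxy-5-[(1S)-1,2,2-trimethylcyclopentyl]phenyl}methyl)-4-methyl-6-[(1S)-1,2,2-trimethylcyclopentyl]benzene-1,2-diol (CNP0137546.1) | Cc1cc([C@@]2(C)CCCC2(C)C)c(O)c(O)c1Cc1cc(O)c(O)c([C@@]2(C)CCCC2(C)C)c1 | target

Total step count: 10
Longest linear sequence: 10 steps (1 → 17; compound 13 enters step 9 a second time as the nucleophile)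

**Steps most likely to fail**

Step 9. The quinone methide may oligomerise, or be reduced back by the catechol, before the C–C bond forms, and the oxidation may stall at phenoxyl-derived dimers. The fallback avoids a free quinone methide and sets out from 13. Peracetylation (Ac2O, pyridine, DMAP) should give (S)-5-methyl-3-(1,2,2-trimethylcyclopentyl)-1,2-phenylene diacetate F1. Wohl–Ziegler bromination of its only benzylic C–H position (NBS, AIBN, PhCF3, reflux) should give (S)-5-(bromomethyl)-3-(1,2,2-trimethylcyclopentyl)-1,2-phenylene diacetate F2. Friedel–Crafts benzylation of a second portion of 13 at C6 with F2 (ZnCl2 cat., CH2Cl2/HFIP, 40 °C) should give 5-({2,3-dihydroxy-6-methyl-4-[(1S)-1,2,2-trimethylcyclopentyl]phenyl}methyl)-3-[(1S)-1,2,2-trimethylcyclopentyl]-1,2-phenylene diacetate F3. Methanolysis (K2CO3 cat., degassed MeOH) brings the material back to the route at 17.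

Step 2. Protodeboronation of the ortho-methoxy boronic acid may outrun transmetalation, and the ortho substituent may erode facial discrimination in the carbopalladation. The fallback sets out from 1 through the aryllithium 2, which is transmetalated with Me2AlCl to (2,3-dimethoxy-5-methylphenyl)dimethylaluminium F4. Copper-catalysed asymmetric conjugate addition of F4 to 4 (Cu(OTf)2, chiral sulfonate-bearing N-heterocyclic carbene ligand of the enantiomeric series leading to the (S)-ketone, THF, −30 °C) comes back to the route at 5.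

Step 6. Hydrazone formation at the carbonyl flanked by the gem-dimethyl group may remain incomplete, and hot KOH may partly cleave the methyl ethers (harmless before step 7). The fallback sets out from 10. Reduction (LiAlH4, THF) should give (3S)-3-(2,3-dimethoxy-5-methylphenyl)-2,2,3-trimethylcyclopentan-1-ol F5 as a mixture of carbinol epimers. Conversion (NaH, CS2, MeI, THF) should give the xanthate O-[(3S)-3-(2,3-dimethoxy-5-methylphenyl)-2,2,3-trimethylcyclopentyl] S-methyl carbonodithioate F6. Barton–McCombie deoxygenation (Bu3SnH, AIBN, toluene, reflux) comes back to the route at 12.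

**Further compounds**
F1 | step 9 | (S)-5-methyl-3-(1,2,2-trimethylcyclopentyl)-1,2-phenylene diacetate | CC(=O)Oc1cc(C)cc([C@@]2(C)CCCC2(C)C)c1OC(C)=O
F2 | step 9 | (S)-5-(bromomethyl)-3-(1,2,2-trimethylcyclopentyl)-1,2-phenylene diacetate | CC(=O)Oc1cc(CBr)cc([C@@]2(C)CCCC2(C)C)c1OC(C)=O
F3 | step 9 | 5-({2,3-dihydroxy-6-methyl-4-[(1S)-1,2,2-trimethylcyclopentyl]phenyl}methyl)-3-[(1S)-1,2,2-trimethylcyclopentyl]-1,2-phenylene diacetate | Cc1cc([C@@]2(C)CCCC2(C)C)c(O)c(O)c1Cc1cc(OC(C)=O)c(OC(C)=O)c([C@@]2(C)CCCC2(C)C)c1
F4 | step 2 | (2,3-dimethoxy-5-methylphenyl)dimethylaluminium | COc1cc(C)cc([Al](C)C)c1OC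
F5 | step 6 | (3S)-3-(2,3-dimethoxy-5-methylphenyl)-2,2,3-trimethylcyclopentan-1-ol (C1 epimers) | COc1cc(C)cc([C@@]2(C)CCC(O)C2(C)C)c1OC
F6 | step 6 | O-[(3S)-3-(2,3-dimethoxy-5-methylphenyl)-2,2,3-trimethylcyclopentyl] S-methyl carbonodithioate | COc1cc(C)cc([C@@]2(C)CCC(OC(=S)SC)C2(C)C)c1OC
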